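## Analysis of the target

The target is a 1H-isochromen-1-one (isocoumarin). Ring A is the benzo ring (C4a, C5–C8, C8a) and ring B the pyranone (C1, O2, C3, C4) with a pentyl group on C3; C6 carries a free hydroxyl. C8 is joined through an ether oxygen to C5' of ring C, which is olivetolic acid: CO2H on C1', OH on C2' and C4', pentyl on C6', and C3' the only ring hydrogen. There is no stereocentre, so no stereochemical relation has to be built; the only geometric question arises in an open-chain intermediate. The enol lactone is opened by alkoxides and its C3=C4 bond can be hydrogenated; the 2,4-dihydroxy-6-alkylbenzoic acid loses CO2 on heating or in acid; the three phenols are electron-rich and oxidisable. The hard part is the diaryl ether: C8 lies peri to the lactone carbonyl and C5' sits between an oxygen and the pentyl chain, so a direct aryl C–O coupling would be hindered on both sides. Ring C is also pentasubstituted, and each substituent has to be placed without a regiochemical choice. The strategy rests on one feature: ring B with its pentyl group is 6-pentyl-2-pyranone, and ring A is fused across the C3–C4 bond of that pyranone (C8a–C4a of the isocoumarin). The four carbons C8, C7, C6 and C5 can therefore hang from pyranone C3 as a dienyl chain that already carries the ether oxygen on C8, and ring A is closed by bonding C5 to C4a.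

## Retrosynthetic reasoning

**19 to 18.** The carboxyl on C1' of 19 is flanked by the pentyl chain and a hydroxyl, and C3' is also free. Bringing in the carboxyl carbon at the end by carboxylation of the free resorcinol would have to choose between C1' and C3' and would expose the enol lactone to a hot basic reagent. The carboxyl is therefore carried from 9 as a benzyl ester. 19 is cut only at three O–benzyl bonds (two ethers and the ester) to give 18, and the forward reaction is a neutral hydrogenolysis at room temperature, which suits an acid that decarboxylates easily.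

**18 to 17.** The O–Si bond at C6 is cut. The C6 oxygen is born as a silyl enol ether, so it arrives as an aryl silyl ether. A tert-butyldimethylsilyl group is chosen over a trimethylsilyl group because the dienol ether and the aryl ether then survive the alcohol released in the ring closure and can be purified.

**17 to 15 (key disconnection).** The C5–C4a bond is cut, and the C5 methoxy group and the C4a hydrogen are added back. This gives triene 15, whose third double bond is the C3–C4 bond of the pyranone. It is the one ring A bond whose cleavage leaves ring B as an untouched pyranone and turns the C8–O bond into a vinyl ether; cutting C8–C8a or a bond of ring B would give up the commercial pyranone 1. The gain is that ring B, its pentyl group and the lactone need no construction, and that no oxidation-state change follows the closure. The forward reaction has to close the triene onto the pyranone double bond (through 16) and then lose the C5 methoxy group with the C4a hydrogen.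

**15 to 14.** The enol O–Si bond is cut. In 14 the methylene between the carbonyl and the methoxy group is the only enolisable position, so the regiochemistry of enolisation is fixed by structure.

**14 to 8 and 13.** The C8–O bond is cut. The ether oxygen comes from phenol 13 and C8 is the β-carbon of ynone 8. A hindered phenoxide adds to an sp carbon far more readily than it couples to a hindered aryl halide, and the β-carbon of 8 is the one attached to the pyranone, so polarity places the oxygen on C8. The forward reaction must also give the double bond with the pyranone and the carbonyl on the same side (E); 14 is a push–pull alkene in which this geometry can equilibrate.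

**8 back to 1.** The C6–C7 bond (acyl to alkynyl) and the C8–C8a bond (alkynyl to pyranone C3) are two sp couplings. C8 and C7 come from 4; C6, C5 and the methoxy group come from 7; the handle on pyranone C3 is the bromide 3, made from 1 through the alkyne stages 5 and 6.

**13 back to 9.** The C5'–O bond is cut. C5' is the only position of 10 that is para to an ether oxygen and it lies next to the pentyl chain, so electrophilic bromination marks it (11); boron and then oxygen replace the bromine (12, 13). 10 is the fully benzylated form of 9.

## Alternatives that were turned down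

**Alternative 1: ring C from acyclic pieces.** The disconnection removes C1'–C6' and C2'–C3' of ring C. In the forward key step dibenzyl malonate A2 adds in Michael fashion to the α-aryloxy enone 3-{[6-(benzyloxy)-1-oxo-3-pentyl-1H-isochromen-8-yl]oxy}non-3-en-2-one A3, and an intramolecular Claisen condensation closes the cyclohexane-1,3-dione A1. Dehydrogenation to the resorcinol and hydrogenolysis would finish the synthesis.
- For it: this is the classical construction of olivetolates; it places all five ring C substituents, carboxyl included, by connectivity, and its key step has much better precedent than the chosen one. On ring C regiochemistry it is as strong as the chosen route.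
- Against it: the key step needs a strong alkoxide base and a malonate anion in the presence of the enol lactone, which such nucleophiles open. A3 is a poor acceptor, with an oxygen donor on the α-carbon and the pentyl group on the β-carbon. Its isocoumarin half must first be made by a separate arene synthesis and then O-alkylated at a peri-hydrogen-bonded phenol. The aromatisation of A1 needs an oxidant that would also attack C4 of the isocoumarin and ring A.
- Comparison: the chosen route joins two fragments that are already at the right oxidation level through a conjugate addition, and after the lactone exists it uses only amines, fluoride buffered with acid, and hydrogen.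

**Alternative 2: Catellani assembly of ring B.** The disconnection removes C4a–C4, C8a–C1 and C1–O2. In the forward key step the aryl iodide 1,5-bis(benzyloxy)-2-(2-iodo-5-methoxyphenoxy)-3-pentylbenzene A5, 2-pentyloxirane A6 and carbon monoxide A7 combine under palladium catalysis to the racemic 3,4-dihydroisocoumarin A4.
- For it: three components close ring B in one operation, the blocked ortho position at C8 suits the ortho-alkylation, and the reaction class is known, which the chosen key step is not.
- Against it: A4 is at the wrong oxidation level, so C3–C4 must be dehydrogenated in a molecule full of benzylic and electron-rich positions, and a stereocentre is made only to be destroyed. The C6 oxygen is a methyl ether that needs a boron trihalide at the end. The diaryl ether of A5 has to be made first by exactly the doubly hindered aryl C–O coupling that the chosen route avoids. Ring C still lacks its carboxyl, so the C1'/C3' problem returns at the last step.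
- Comparison: the chosen route delivers the isocoumarin at the correct oxidation level with the carboxyl already in place, and everything after its key step is deprotection.

**Alternative 3: Danheiser benzannulation for ring A.** The disconnection removes C6–C7, C8–C8a and C5–C6. In the forward key step 3-methylcyclobut-2-en-1-one A9 and the aryl ethynyl ether 1,5-bis(benzyloxy)-2-(ethynyloxy)-3-pentylbenzene A10 react through a vinylketene to give 3-[2,4-bis(benzyloxy)-6-pentylphenoxy]-5-methylphenol A8.
- For it: the benzannulation with alkynyl ethers is established and regiospecific, and the ether oxygen travels on the alkyne, so no diaryl ether coupling is needed. On precedent of the key step and on regiocontrol in ring A it is stronger than the chosen route.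
- Against it: A8 has neither C1 nor ring B. C1 would have to enter at C8a, the most hindered position between the aryloxy and methyl groups, while the positions ortho to the free hydroxyl are more reactive. Ring B then needs lateral metalation, acylation and lactonisation, and ring C still needs its carboxyl. A10 requires strong-base chemistry on a hindered phenol, and A9 is volatile and must be prepared.
- Comparison: the chosen route takes ring B ready-made from 1 and needs two steps after its key step, where this alternative needs the longest sequence after its key step of all three.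

Key step: step 10

Assumption: olivetolic acid 9 is bought as a catalogue research chemical, so the carboxyl carbon of ring C is present from the first step of that branch.

## Route

**Step 1**
Reactants: 1 6-pentyl-2H-pyran-2-one
Product: 3 3-bromo-6-pentyl-2H-pyran-2-one, via 3,4-dibromo-3,4-dihydropyranone 2 (not isolated)
Conditions: Br2 (1.0 equiv), CH2Cl2, 0 °C → rt, dark; then Et3N, 0 °C
Reagents that add atoms: bromine, BrBr
Why: Ionic bromination–dehydrobromination of a 2-pyranone: bromine adds across the C3–C4 bond of the unsaturated lactone and the amine removes the acidic C3 hydrogen with loss of the C4 bromide, the established way from a 2-pyranone to its 3-bromo derivative. One equivalent of bromine and exclusion of light should keep C5 substitution and side-chain bromination down.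

**Step 2**
Reactants: 3 3-bromo-6-pentyl-2H-pyran-2-one; 4 trimethylsilylacetylene
Product: 5 6-pentyl-3-[(trimethylsilyl)ethynyl]-2H-pyran-2-one
Conditions: PdCl2(PPh3)2 (3 mol%), CuI (5 mol%), Et3N, THF, rt → 40 °C
Reagents that add atoms: none
Why: Sonogashira coupling; the C–Br bond α to the lactone carbonyl is a good partner for oxidative addition, and the mild amine does not open the pyranone.

**Step 3**
Reactants: 5 6-pentyl-3-[(trimethylsilyl)ethynyl]-2H-pyran-2-one
Product: 6 3-ethynyl-6-pentyl-2H-pyran-2-one
Conditions: Bu4NF (1.1 equiv), AcOH (1.1 equiv), THF, 0 °C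
Reagents that add atoms: none
Why: Fluoride-induced protodesilylation of an alkynylsilane; the acetic acid buffer keeps alkoxide-type bases away from the pyranone ring.

**Step 4**
Reactants: 6 3-ethynyl-6-pentyl-2H-pyran-2-one; 7 methoxyacetyl chloride
Product: 8 3-(4-methoxy-3-oxobut-1-yn-1-yl)-6-pentyl-2H-pyran-2-one
Conditions: PdCl2(PPh3)2 (2 mol%), CuI (4 mol%), Et3N (1.2 equiv, slow addition), THF, rt
Reagents that add atoms: none
Why: Acyl Sonogashira coupling of a terminal alkyne with an acid chloride to the ynone; the amine is kept near one equivalent and added slowly so that ketene formation from the α-alkoxy acid chloride does not compete.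

**Step 5**
Reactants: 9 olivetolic acid (2,4-dihydroxy-6-pentylbenzoic acid)
Product: 10 benzyl 2,4-bis(benzyloxy)-6-pentylbenzoate
Conditions: BnBr (3.5 equiv), K2CO3 (4 equiv), DMF, rt → 60 °C
Reagents that add atoms: benzyl bromide, BrCc1ccccc1
Why: Williamson alkylation of the carboxylate and both phenoxides; the carboxylate is esterified first at room temperature, which removes the risk of decarboxylation before the hydrogen-bonded C2' phenol is benzylated on warming.

**Step 6**
Reactants: 10 benzyl 2,4-bis(benzyloxy)-6-pentylbenzoate
Product: 11 benzyl 4,6-bis(benzyloxy)-3-bromo-2-pentylbenzoate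
Conditions: NBS (1.05 equiv), MeCN, 0 °C → rt, dark
Reagents that add atoms: N-bromosuccinimide, O=C1CCC(=O)N1Br
Why: Electrophilic aromatic bromination; C5' is para to the C2' ether and ortho to the C4' ether, whereas C3' is only ortho to both and buttressed by two benzyloxy groups, the same preference that 1,3-dialkoxy-5-alkylbenzenes show for the position next to the alkyl group.

**Step 7**
Reactants: 11 benzyl 4,6-bis(benzyloxy)-3-bromo-2-pentylbenzoate
Product: 13 benzyl 4,6-bis(benzyloxy)-3-hydroxy-2-pentylbenzoate, via pinacol boronate 12 (not isolated)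
Conditions: B2pin2, Pd2(dba)3 (2 mol%), XPhos (8 mol%), KOAc, dioxane, 100 °C; then 30% H2O2, 1 M NaOH, THF, 0 °C
Reagents that add atoms: bis(pinacolato)diboron, CC1(C)OB(OC1(C)C)B1OC(C)(C)C(C)(C)O1 (boron of 12); hydrogen peroxide, OO (phenol oxygen of 13)
Why: Miyaura borylation with a bulky biarylphosphine suited to di-ortho-substituted aryl bromides, then oxidation of the C–B bond at the same carbon. The benzyl ester is flanked on both sides and should not be hydrolysed in the short, cold basic oxidation.

**Step 8**
Reactants: 8 3-(4-methoxy-3-oxobut-1-yn-1-yl)-6-pentyl-2H-pyran-2-one; 13 benzyl 4,6-bis(benzyloxy)-3-hydroxy-2-pentylbenzoate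
Product: 14 benzyl 4,6-bis(benzyloxy)-3-{[(1E)-4-methoxy-3-oxo-1-(2-oxo-6-pentyl-2H-pyran-3-yl)but-1-en-1-yl]oxy}-2-pentylbenzoate
Conditions: DABCO (20 mol%), MeCN, rt
Reagents that add atoms: none
Why: Amine-catalysed oxa-Michael addition of the phenol to the ynone; the oxygen attacks the β-carbon, which is the one on the pyranone. The β-aryloxy enone is a push–pull alkene whose isomers interconvert under the catalyst by addition–elimination, and the E isomer (aryloxy anti to the carbonyl, as in enol ethers of 1,3-diketones) is the one expected to prevail. Any Z isomer is separated and returned to the same conditions.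

**Step 9**
Reactants: 14 benzyl 4,6-bis(benzyloxy)-3-{[(1E)-4-methoxy-3-oxo-1-(2-oxo-6-pentyl-2H-pyran-3-yl)but-1-en-1-yl]oxy}-2-pentylbenzoate
Product: 15 benzyl 4,6-bis(benzyloxy)-3-({(1E,3Z)-3-[(tert-butyldimethylsilyl)oxy]-4-methoxy-1-(2-oxo-6-pentyl-2H-pyran-3-yl)buta-1,3-dien-1-yl}oxy)-2-pentylbenzoate
Conditions: TBSOTf (1.3 equiv), Et3N (2.5 equiv), CH2Cl2, −20 → 0 °C
Reagents that add atoms: tert-butyldimethylsilyl trifluoromethanesulfonate, CC(C)(C)[Si](C)(C)OS(=O)(=O)C(F)(F)F
Why: Soft enolisation of a β-alkoxy enone to its 3-silyloxy diene, the standard entry to 1-alkoxy-3-silyloxybutadienes. The methylene between carbonyl and methoxy is the only enolisable position, and the Z enol ether (methoxy on the side of the silyloxy group, pointing away from the diene) is the usual outcome for α-alkoxy ketones.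

**Step 10**
Reactants: 15 benzyl 4,6-bis(benzyloxy)-3-({(1E,3Z)-3-[(tert-butyldimethylsilyl)oxy]-4-methoxy-1-(2-oxo-6-pentyl-2H-pyran-3-yl)buta-1,3-dien-1-yl}oxy)-2-pentylbenzoate
Product: 17 benzyl 4,6-bis(benzyloxy)-3-({6-[(tert-butyldimethylsilyl)oxy]-1-oxo-3-pentyl-1H-isochromen-8-yl}oxy)-2-pentylbenzoate, via 5-methoxy-4a,5-dihydroisochromenone 16 (not isolated)
Conditions: degassed o-xylene (0.01 M), 2,6-lutidine (0.1 equiv), 140 °C, Ar; then camphorsulfonic acid (0.2 equiv), rt
Reagents that add atoms: none
Why: Proposed new method: the pyranone C3–C4 bond, the aryloxy-bearing C8=C7 bond and the silyl enol ether C6=C5 bond form a 1,3,5-hexatriene whose central double bond holds the two ends cis, so thermal disrotatory 6π-electrocyclisation should bond C5 to C4a and close the six-membered carbocycle of ring A as dihydroisochromenone 16. Methanol is then lost across C4a–C5 (ionisation of the doubly allylic C5–O bond on the acid finish and loss of the C4a proton), which aromatises ring A to 17. The closest known reaction type is the thermal 6π-electrocyclisation and alcohol or amine elimination of dienyl heteroarenes, such as 2,3-divinylindoles giving carbazoles; what has not been shown is a 2-pyranone C3–C4 bond serving as the third double bond. The triene carries the lactone carbonyl on its second carbon and oxygen donors on its third, fifth and sixth carbons, the push–pull pattern that lowers the barrier of hexatriene closure, and the pyranone gives up only a small resonance energy, so closure near 140 °C is a reasonable expectation. The two transient stereocentres of 16 (C4a and C5, hydrogens cis) are set by the disrotatory motion and the alkene geometries and are erased on aromatisation, so no stereocontrol is required. Regiochemistry is fixed by connectivity: there is one hexatriene only, C5 carries the methoxy group and C4a a hydrogen, and the aryloxy and silyloxy groups sit on sp2 carbons C8 and C6 and cannot leave. The step needs ring closure to win over intermolecular Diels–Alder reaction of the pyranone diene, which high dilution secures, and it needs the 1E geometry set in step 8, since the 1Z isomer cannot reach the reactive conformation.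

**Step 11**
Reactants: 17 benzyl 4,6-bis(benzyloxy)-3-({6-[(tert-butyldimethylsilyl)oxy]-1-oxo-3-pentyl-1H-isochromen-8-yl}oxy)-2-pentylbenzoate
Product: 18 benzyl 4,6-bis(benzyloxy)-3-[(6-hydroxy-1-oxo-3-pentyl-1H-isochromen-8-yl)oxy]-2-pentylbenzoate
Conditions: Bu4NF (1.1 equiv), AcOH (1.1 equiv), THF, 0 °C
Reagents that add atoms: none
Why: Fluoride cleavage of an aryl silyl ether, fast here because the C6 phenoxide is a vinylogous carboxylate; the buffer protects the enol lactone.

**Step 12**
Reactants: 18 benzyl 4,6-bis(benzyloxy)-3-[(6-hydroxy-1-oxo-3-pentyl-1H-isochromen-8-yl)oxy]-2-pentylbenzoate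
Product: 19 4,6-dihydroxy-3-[(6-hydroxy-1-oxo-3-pentyl-1H-isochromen-8-yl)oxy]-2-pentylbenzoic acid
Conditions: H2 (1 atm), 10% Pd/C, EtOAc, rt; filtration and evaporation below 30 °C
Reagents that add atoms: none
Why: Hydrogenolysis of two benzyl ethers and the benzyl ester under neutral conditions; O-benzyl cleavage should be much faster than saturation of the trisubstituted, arene-conjugated C3=C4 bond, and the reaction is stopped after uptake of three equivalents of hydrogen.

## Compound list

1 | 6-pentyl-2H-pyran-2-one | CCCCCc1cccc(=O)o1 | starting material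
2 | 3,4-dibromo-6-pentyl-3,4-dihydro-2H-pyran-2-one (racemic, mixture of diastereomers; not isolated) | CCCCCC1=CC(Br)C(Br)C(=O)O1 | intermediate
3 | 3-bromo-6-pentyl-2H-pyran-2-one | CCCCCc1ccc(Br)c(=O)o1 | intermediate
4 | trimethylsilylacetylene | C#C[Si](C)(C)C | starting material
5 | 6-pentyl-3-[(trimethylsilyl)ethynyl]-2H-pyran-2-one | CCCCCc1ccc(C#C[Si](C)(C)C)c(=O)o1 | intermediate
6 | 3-ethynyl-6-pentyl-2H-pyran-2-one | CCCCCc1ccc(C#C)c(=O)o1 | intermediate
7 | methoxyacetyl chloride | COCC(=O)Cl | starting material
8 | 3-(4-methoxy-3-oxobut-1-yn-1-yl)-6-pentyl-2H-pyran-2-one | CCCCCc1ccc(C#CC(=O)COC)c(=O)o1 | intermediate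
9 | olivetolic acid (2,4-dihydroxy-6-pentylbenzoic acid) | CCCCCc1cc(O)cc(O)c1C(=O)O | starting material
10 | benzyl 2,4-bis(benzyloxy)-6-pentylbenzoate | CCCCCc1cc(OCc2ccccc2)cc(OCc2ccccc2)c1C(=O)OCc1ccccc1 | intermediate
11 | benzyl 4,6-bis(benzyloxy)-3-bromo-2-pentylbenzoate | CCCCCc1c(Br)c(OCc2ccccc2)cc(OCc2ccccc2)c1C(=O)OCc1ccccc1 | intermediate
12 | benzyl 4,6-bis(benzyloxy)-2-pentyl-3-(4,4,5,5-tetramethyl-1,3,2-dioxaborolan-2-yl)benzoate (not isolated) | CCCCCc1c(B2OC(C)(C)C(C)(C)O2)c(OCc2ccccc2)cc(OCc2ccccc2)c1C(=O)OCc1ccccc1 | intermediate
13 | benzyl 4,6-bis(benzyloxy)-3-hydroxy-2-pentylbenzoate | CCCCCc1c(O)c(OCc2ccccc2)cc(OCc2ccccc2)c1C(=O)OCc1ccccc1 | intermediate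
14 | benzyl 4,6-bis(benzyloxy)-3-{[(1E)-4-methoxy-3-oxo-1-(2-oxo-6-pentyl-2H-pyran-3-yl)but-1-en-1-yl]oxy}-2-pentylbenzoate | CCCCCc1ccc(/C(Oc2c(OCc3ccccc3)cc(OCc3ccccc3)c(C(=O)OCc3ccccc3)c2CCCCC)=C\C(=O)COC)c(=O)o1 | intermediate
15 | benzyl 4,6-bis(benzyloxy)-3-({(1E,3Z)-3-[(tert-butyldimethylsilyl)oxy]-4-methoxy-1-(2-oxo-6-pentyl-2H-pyran-3-yl)buta-1,3-dien-1-yl}oxy)-2-pentylbenzoate | CCCCCc1ccc(/C(Oc2c(OCc3ccccc3)cc(OCc3ccccc3)c(C(=O)OCc3ccccc3)c2CCCCC)=C\C(O[Si](C)(C)C(C)(C)C)=C\OC)c(=O)o1 | intermediate
16 | benzyl 4,6-bis(benzyloxy)-3-({6-[(tert-butyldimethylsilyl)oxy]-5-methoxy-1-oxo-3-pentyl-4a,5-dihydro-1H-isochromen-8-yl}oxy)-2-pentylbenzoate (racemic, 4a-H and 5-H cis, rac-(4aR,5R); not isolated) | CCCCCC1=C[C@H]2[C@@H](OC)C(O[Si](C)(C)C(C)(C)C)=CC(Oc3c(OCc4ccccc4)cc(OCc4ccccc4)c(C(=O)OCc4ccccc4)c3CCCCC)=C2C(=O)O1 | intermediate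
17 | benzyl 4,6-bis(benzyloxy)-3-({6-[(tert-butyldimethylsilyl)oxy]-1-oxo-3-pentyl-1H-isochromen-8-yl}oxy)-2-pentylbenzoate | CCCCCc1cc2cc(O[Si](C)(C)C(C)(C)C)cc(Oc3c(OCc4ccccc4)cc(OCc4ccccc4)c(C(=O)OCc4ccccc4)c3CCCCC)c2c(=O)o1 | intermediate
18 | benzyl 4,6-bis(benzyloxy)-3-[(6-hydroxy-1-oxo-3-pentyl-1H-isochromen-8-yl)oxy]-2-pentylbenzoate | CCCCCc1cc2cc(O)cc(Oc3c(OCc4ccccc4)cc(OCc4ccccc4)c(C(=O)OCc4ccccc4)c3CCCCC)c2c(=O)o1 | intermediate
19 | 4,6-dihydroxy-3-[(6-hydroxy-1-oxo-3-pentyl-1H-isochromen-8-yl)oxy]-2-pentylbenzoic acid | CCCCCc1cc2cc(O)cc(Oc3c(O)cc(O)c(C(=O)O)c3CCCCC)c2c(=O)o1 | target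

## Step count and least certain steps

Total step count: 12. Longest linear sequence: 9 steps (1 → 3 → 5 → 6 → 8 → 14 → 15 → 17 → 18 → 19); the ring C branch (9 → 10 → 11 → 13) joins at step 8.

**Step 10 (key step, bears the label "Proposed new method:").** The closure may fail at temperatures the silyl dienol ether tolerates, because the pyranone double bond is reluctant to leave conjugation. Bimolecular cycloaddition of the pyranone diene or hydrolytic loss of the enol ether may then take over. Hydrogen shifts in 16 before the elimination could also move the silyloxy carbon to sp3 and open loss of silanol as a second aromatisation path. The fallback uses known arene chemistry, sets out from 13 and comes back at 19. Methyl orsellinate F1 is benzylated at the free para hydroxyl (BnBr, K2CO3, acetone) to methyl 4-(benzyloxy)-2-hydroxy-6-methylbenzoate F2, and this is converted with Tf2O and pyridine into methyl 4-(benzyloxy)-2-methyl-6-{[(trifluoromethyl)sulfonyl]oxy}benzoate F3. Palladium-catalysed diaryl ether formation between F3 and 13 (Pd(OAc)2, tBuXPhos, K3PO4, toluene, 100 °C) should give benzyl 4,6-bis(benzyloxy)-3-[5-(benzyloxy)-2-(methoxycarbonyl)-3-methylphenoxy]-2-pentylbenzoate F4. Lateral lithiation of its toluate methyl group (LiN(iPr)2, THF, −78 °C) and acylation with N-methoxy-N-methylhexanamide F5 gives the keto ester benzyl 4,6-bis(benzyloxy)-3-[5-(benzyloxy)-2-(methoxycarbonyl)-3-(2-oxoheptyl)phenoxy]-2-pentylbenzoate F6. Acid-catalysed enol lactonisation (TsOH, toluene, 80 °C) closes ring B to benzyl 4,6-bis(benzyloxy)-3-{[6-(benzyloxy)-1-oxo-3-pentyl-1H-isochromen-8-yl]oxy}-2-pentylbenzoate F7, and hydrogenolysis as in step 12 gives 19.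

**Step 9.** The dienol ether may hydrolyse on isolation, the C8=C7 geometry may scramble through the O-silylated oxocarbenium ion, and the silyl triflate may activate the pyranone. The fallback replaces soft enolisation and a silyl group by hard enolisation and an acyl group that the last step removes; it sets out from 14 and comes back at 19. Deprotonation with KN(SiMe3)2 in THF at −78 °C and trapping with benzyl chloroformate should give the dienyl carbonate benzyl 4,6-bis(benzyloxy)-3-({(1E,3Z)-3-{[(benzyloxy)carbonyl]oxy}-4-methoxy-1-(2-oxo-6-pentyl-2H-pyran-3-yl)buta-1,3-dien-1-yl}oxy)-2-pentylbenzoate F8. Heating under the conditions of step 10 should lead, through the dihydro compound benzyl 4,6-bis(benzyloxy)-3-[(6-{[(benzyloxy)carbonyl]oxy}-5-methoxy-1-oxo-3-pentyl-4a,5-dihydro-1H-isochromen-8-yl)oxy]-2-pentylbenzoate F9, to the aryl carbonate benzyl 4,6-bis(benzyloxy)-3-[(6-{[(benzyloxy)carbonyl]oxy}-1-oxo-3-pentyl-1H-isochromen-8-yl)oxy]-2-pentylbenzoate F10. Hydrogenolysis as in step 12 cleaves the carbonate together with the other benzyl groups and gives 19.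

**Step 8.** The di-ortho-substituted phenol may add slowly, which would leave the amine catalyst or the phenoxide time to attack the pyranone ring or to oligomerise the ynone; the double-bond isomers may also equilibrate to an unfavourable mixture. The fallback replaces addition to the alkyne by addition–elimination on a vinyl halide, sets out from 8 and comes back at 14. Hydrochlorination of 8 (LiCl, AcOH, rt) should give the β-chlorovinyl ketone 3-[(1Z)-1-chloro-4-methoxy-3-oxobut-1-en-1-yl]-6-pentyl-2H-pyran-2-one F11. Stoichiometric potassium phenoxide of 13 (K2CO3, DMF, rt) then displaces chloride to 14, whose geometry equilibrates in the presence of the phenoxide.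

**Step 7.** Oxidative addition into the di-ortho-substituted, electron-rich aryl bromide may be slow, and protodebromination may outrun borylation. The fallback installs the oxygen through a carbon substituent and an oxidative rearrangement; it sets out from 10 and comes back at 13. Rieche formylation of 10 (Cl2CHOMe, AgOTf, CH2Cl2, −78 °C) at C5' should give benzyl 4,6-bis(benzyloxy)-3-formyl-2-pentylbenzoate F12. Baeyer–Villiger oxidation (mCPBA, CH2Cl2, 0 °C) gives the formate benzyl 4,6-bis(benzyloxy)-3-(formyloxy)-2-pentylbenzoate F13, and methanolysis (K2CO3, MeOH, 0 °C) gives 13.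

**Step 12.** The C3=C4 bond of the isocoumarin may be reduced, the benzyl ether next to the hindered ester may be cleaved incompletely, and the free acid may decarboxylate during isolation. The fallback replaces reductive cleavage by Lewis-acid cleavage with a cation scavenger; it sets out from 18 and comes back at 19: BCl3 and pentamethylbenzene in CH2Cl2 at −78 °C, with a cold neutral work-up. It makes no new compound (F0).

## Further compounds

F1 | step 10 | methyl orsellinate (methyl 2,4-dihydroxy-6-methylbenzoate) | COC(=O)c1c(C)cc(O)cc1O
F2 | step 10 | methyl 4-(benzyloxy)-2-hydroxy-6-methylbenzoate | COC(=O)c1c(C)cc(OCc2ccccc2)cc1O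
F3 | step 10 | methyl 4-(benzyloxy)-2-methyl-6-{[(trifluoromethyl)sulfonyl]oxy}benzoate | COC(=O)c1c(C)cc(OCc2ccccc2)cc1OS(=O)(=O)C(F)(F)F
F4 | step 10 | benzyl 4,6-bis(benzyloxy)-3-[5-(benzyloxy)-2-(methoxycarbonyl)-3-methylphenoxy]-2-pentylbenzoate | COC(=O)c1c(C)cc(OCc2ccccc2)cc1Oc1c(OCc2ccccc2)cc(OCc2ccccc2)c(C(=O)OCc2ccccc2)c1CCCCC
F5 | step 10 | N-methoxy-N-methylhexanamide | CCCCCC(=O)N(C)OC
F6 | step 10 | benzyl 4,6-bis(benzyloxy)-3-[5-(benzyloxy)-2-(methoxycarbonyl)-3-(2-oxoheptyl)phenoxy]-2-pentylbenzoate | COC(=O)c1c(CC(=O)CCCCC)cc(OCc2ccccc2)cc1Oc1c(OCc2ccccc2)cc(OCc2ccccc2)c(C(=O)OCc2ccccc2)c1CCCCC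
F7 | step 10 | benzyl 4,6-bis(benzyloxy)-3-{[6-(benzyloxy)-1-oxo-3-pentyl-1H-isochromen-8-yl]oxy}-2-pentylbenzoate | CCCCCc1cc2cc(OCc3ccccc3)cc(Oc3c(OCc4ccccc4)cc(OCc4ccccc4)c(C(=O)OCc4ccccc4)c3CCCCC)c2c(=O)o1
F8 | step 9 | benzyl 4,6-bis(benzyloxy)-3-({(1E,3Z)-3-{[(benzyloxy)carbonyl]oxy}-4-methoxy-1-(2-oxo-6-pentyl-2H-pyran-3-yl)buta-1,3-dien-1-yl}oxy)-2-pentylbenzoate | CCCCCc1ccc(/C(Oc2c(OCc3ccccc3)cc(OCc3ccccc3)c(C(=O)OCc3ccccc3)c2CCCCC)=C\C(OC(=O)OCc2ccccc2)=C\OC)c(=O)o1
F9 | step 9 | benzyl 4,6-bis(benzyloxy)-3-[(6-{[(benzyloxy)carbonyl]oxy}-5-methoxy-1-oxo-3-pentyl-4a,5-dihydro-1H-isochromen-8-yl)oxy]-2-pentylbenzoate (racemic, 4a-H and 5-H cis; not isolated) | CCCCCC1=C[C@H]2[C@@H](OC)C(OC(=O)OCc3ccccc3)=CC(Oc3c(OCc4ccccc4)cc(OCc4ccccc4)c(C(=O)OCc4ccccc4)c3CCCCC)=C2C(=O)O1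
F10 | step 9 | benzyl 4,6-bis(benzyloxy)-3-[(6-{[(benzyloxy)carbonyl]oxy}-1-oxo-3-pentyl-1H-isochromen-8-yl)oxy]-2-pentylbenzoate | CCCCCc1cc2cc(OC(=O)OCc3ccccc3)cc(Oc3c(OCc4ccccc4)cc(OCc4ccccc4)c(C(=O)OCc4ccccc4)c3CCCCC)c2c(=O)o1
F11 | step 8 | 3-[(1Z)-1-chloro-4-methoxy-3-oxobut-1-en-1-yl]-6-pentyl-2H-pyran-2-one | CCCCCc1ccc(/C(Cl)=C/C(=O)COC)c(=O)o1
F12 | step 7 | benzyl 4,6-bis(benzyloxy)-3-formyl-2-pentylbenzoate | CCCCCc1c(C=O)c(OCc2ccccc2)cc(OCc2ccccc2)c1C(=O)OCc1ccccc1
F13 | step 7 | benzyl 4,6-bis(benzyloxy)-3-(formyloxy)-2-pentylbenzoate | CCCCCc1c(OC=O)c(OCc2ccccc2)cc(OCc2ccccc2)c1C(=O)OCc1ccccc1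
F0 | step 12 | none | none
A1 | alternative 1 | benzyl 3-{[6-(benzyloxy)-1-oxo-3-pentyl-1H-isochromen-8-yl]oxy}-4,6-dioxo-2-pentylcyclohexane-1-carboxylate (mixture of stereoisomers and enol forms) | CCCCCC1C(Oc2cc(OCc3ccccc3)cc3cc(CCCCC)oc(=O)c23)C(=O)CC(=O)C1C(=O)OCc1ccccc1
A2 | alternative 1 | dibenzyl malonate | O=C(CC(=O)OCc1ccccc1)OCc1ccccc1
A3 | alternative 1 | 3-{[6-(benzyloxy)-1-oxo-3-pentyl-1H-isochromen-8-yl]oxy}non-3-en-2-one (alkene geometry not specified) | CCCCCC=C(Oc1cc(OCc2ccccc2)cc2cc(CCCCC)oc(=O)c12)C(C)=O
A4 | alternative 2 | 8-[2,4-bis(benzyloxy)-6-pentylphenoxy]-6-methoxy-3-pentyl-3,4-dihydro-1H-isochromen-1-one (racemic) | CCCCCC1Cc2cc(OC)cc(Oc3c(OCc4ccccc4)cc(OCc4ccccc4)cc3CCCCC)c2C(=O)O1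
A5 | alternative 2 | 1,5-bis(benzyloxy)-2-(2-iodo-5-methoxyphenoxy)-3-pentylbenzene | COc1ccc(I)c(Oc2c(OCc3ccccc3)cc(OCc3ccccc3)cc2CCCCC)c1
A6 | alternative 2 | 2-pentyloxirane (racemic) | CCCCCC1CO1
A7 | alternative 2 | carbon monoxide | [C-]#[O+]
A8 | alternative 3 | 3-[2,4-bis(benzyloxy)-6-pentylphenoxy]-5-methylphenol | Cc1cc(O)cc(Oc2c(OCc3ccccc3)cc(OCc3ccccc3)cc2CCCCC)c1
A9 | alternative 3 | 3-methylcyclobut-2-en-1-one | CC1=CC(=O)C1
A10 | alternative 3 | 1,5-bis(benzyloxy)-2-(ethynyloxy)-3-pentylbenzene | C#COc1c(OCc2ccccc2)cc(OCc2ccccc2)cc1CCCCC
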